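## Structural features

Mollicellin A is an achiral, tetracyclic depsidone. Ring A is a benzene with six different substituents in the order C1′ (lactone carbonyl), C2′ (diaryl ether oxygen), C3′ (formyl), C4′ (hydroxyl), C5′ (hydrogen) and C6′ (methyl). Ring B is the benzene of a 2,2-dimethylchroman-4-one with methyl at C5, the ether oxygen at C6, the ester oxygen at C7 and its only hydrogen at C8. The two benzene rings are joined twice, through the C2′–O–C6 ether and the C1′–C(=O)–O–C7 ester, and these two links close the central seven-membered dioxepinone lactone. There is no stereocentre, so every problem is one of regiochemistry and chemoselectivity. The aryl ester of the lactone is opened by hydroxide, alkoxides and amines, the salicylaldehyde is sensitive to peroxides, and the chromanone has an electrophilic ketone and can open by retro-oxa-Michael reaction under strong base. The real difficulty is the diaryl ether between two carbons that each carry two ortho substituents, together with the seven-membered ring and the need to tell O6 from O7 on ring B. The key step uses the fact that the six carbons of ring A fall into three adjacent pairs, C6′/C1′, C2′/C3′ and C4′/C5′. The first pair with its carbonyl is a but-2-ynoate on O7, the second is an ethynyl ether on O6, and the third is a boron-bearing alkyne, so joining three alkynes makes ring A and the lactone with the hindered C–O bonds already in place.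

## Logic of the disconnections

21 to 20: the C3′–CHO bond is cut. The aldehyde would not survive the peroxide step that makes the phenol, so it is added last. C3′ lies between the phenol and the ether oxygen, where a titanium phenoxide can deliver an electrophile. The forward step must choose C3′ over C5′ (next to the methyl group) and over C8–H of ring B.

20 to 19: the C4′–O bond is exchanged for C4′–B. An oxygen substituent on the third alkyne would not orient it reliably, whereas a bulky boryl group does, and an aryl boronate is oxidised under mild conditions. The oxidant must be close to neutral so that the lactone stays closed.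

19 to 17 and 18: the bonds C1′–C2′, C3′–C4′ and C5′–C6′ are cut. Ring A and the seven-membered lactone disappear together and what remains is ring B with two small alkynyl groups on its neighbouring oxygens, plus a two-carbon boron reagent. The forward step must form the seven-membered ring faster than 18 trimerises, and must place boron next to the CH terminus and not next to the methyl-bearing one.

17 to 14 and 15: the ester C–O bond at O7 is cut. The ynoate is a Michael acceptor and tolerates neither organolithium reagents nor long exposure to amines, so it is put on last. Carboxylic acids add across ynol ethers, so 15 must be activated as 16 before it meets 14.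

14 to 11: the C≡C bond is traced back to the (E)-dichlorovinyl ether (loss of HCl, then exchange of Cl for Li and protonation). The forward step uses n-BuLi beside an aryl ketone and a phenol. Both are masked in the flask as enolate and phenoxide by an amide base (12, 13), so no separate protection is needed.

11 to 10, and 10 to 8 and 9: the O7–allyl bond is restored and the O6–vinyl bond is cut. O7 must be blocked while the 6-phenoxide adds to the dichloroacetylene made from 9. A silyl or acyl group on O7 would migrate to O6 as soon as the 6-phenoxide forms, because the 7-phenoxide, para to the ketone, is the more stable anion. An allyl ether cannot migrate. It is removed at the robust dichlorovinyl stage, so the palladium catalyst never meets the ynol ether.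

8 to 7: the O7–allyl bond is cut. The 7-hydroxyl is a vinylogous acid and the less hindered of the two, so one equivalent of weak base should alkylate it alone.

7 to 6 to 5: the C7–O bond is traced back to a C7–CHO bond and then to C7–H. C7 is the only free position ortho to the 6-hydroxyl, so ortho-formylation followed by aryl migration to oxygen installs the second oxygen without any question of position.

5 to 3 and 4: the pyranone is cut at C2–C3 (aldol) and O1–C2 (oxa-Michael). This gives a simple acetophenone and 4. Only the hydroxyl ortho to the acetyl group can cyclise.

3 to 1: the C–O bond para to the phenol is cut. The para position of 1 is free and persulfate attacks there, so the first step sets the oxygen that later carries the ethynyl group.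

## Other disconnections considered

Alternative 1: The cut removes ring B and the pyranone together, at C8a–C4a, C5–C6 and C6–C7, with C6 coming from carbon monoxide. In the forward direction the pentacarbonylchromium alkoxy(alkenyl)carbene A1 is heated. Its alkoxy oxygen is the future O1, and three atoms away it carries a ketal-masked methyl alkynyl ketone. The alkyne inserts into the chromium–carbene bond, CO inserts, and the dienylketene closes onto the benzyloxy-bearing alkenyl carbon to give A2.
- In its favour: A2 arrives with every ring B substituent placed, O6 free and O7 benzylated. The two oxygens are differentiated by construction and not by an acidity difference, and the ketone is already a ketal, which would make the later alkyllithium step trouble-free. On these two points it is the better plan.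
- Against it: the carbene needs a tertiary alkoxy group, which cannot be introduced by the usual O-alkylation of the acyl chromate and only poorly by alcohol exchange. The three-atom tether forces the bulky ketal-bearing alkyne carbon next to the carbene carbon, against the normal steric preference, so cyclopentannulation or intermolecular insertion may win. Zerovalent chromium from Cr(CO)6 is used stoichiometrically. The benzyl group on O7 cannot be removed by hydrogenolysis once a chlorovinyl or alkynyl ether is present.
- Comparison: it solves only the half of the molecule that the chosen plan makes in five classical steps from 1, and leaves the hindered ether and the lactone untouched. Making A1 needs about as many steps as making 8. It is therefore equal at best in step count, better in oxygen differentiation and ketone masking, and much less secure in mechanism.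

Alternative 2: The cut removes two substituents from ring B of a finished depsidone, the C6–CH3 bond and the C7–alkynyl bond of A4 (dibenzodioxepinone numbering). In the forward direction Pd(OAc)2, a phosphine and a strained bicyclic alkene relay convert the aryl iodide A3 into a palladacycle. This is methylated at the free ortho C–H by a methyl sulfonate and then, after extrusion of the relay, coupled at the original C–I carbon with a terminal alkyne carrying the dimethyl carbinol, giving A4.
- In its favour: it needs no ynol ether and no organolithium, both new bonds form at positions fixed by the iodide, and the precursors are ordinary protected phenols. In robustness of the intermediates before the key step it is the better plan.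
- Against it: it closes no ring, so the hindered diaryl ether, the seven-membered lactone and the substitution of ring A must all be solved before A3 exists. Carbonate base at about 100 °C with a phosphine and palladium is a poor match for a base-labile depsidone lactone and a free aldehyde. The tertiary propargylic alcohol can lose acetone under these conditions. After A4 the alkyne must be turned into the enone (Meyer–Schuster rearrangement), two aryl methyl ethers must be cleaved with a boron halide next to an aldehyde and a lactone, and the pyranone must be closed.
- Comparison: structurally it addresses the easy part. Mechanistically it is well founded for simple aryl iodides but untested on such a substrate. It needs at least three steps after its key step against two here, and the steps to A3 are not counted in that figure.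

Alternative 3: The cut is the same ring A, but as a vinylketene plus one alkyne: C4′–C3′, C1′–C2′ and C4′–C5′. In the forward direction Wolff rearrangement of the diazo ketoester A5 (isopropenyl migration) gives an ester-substituted vinylketene. This adds to the ynol ether A6 by (2+2) cycloaddition, the cyclobutenone opens in a four-electron process, and the dienylketene closes in a six-electron process to the phenol A7.
- In its favour: ynol ethers are the classical partners of this benzannulation. The hydroxyl at C4′ is delivered directly and its position is fixed by the polarity of the cycloaddition (the ketene carbonyl carbon bonds to the CH terminus of the ynol ether) and not by a steric preference. No strained metallacycle is needed, and the benzyl group on O7 survives n-BuLi and is removed only after the alkyne is consumed. On regiocontrol and on protecting-group comfort it is the better plan.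
- Against it: the ketene is also an acylketene, which can react with the electron-rich alkyne as an oxadiene and give a pyranone. Wolff rearrangement of a 2-diazo-1,3-dicarbonyl compound needs short-wavelength light or high temperature, and the aryl ketone of ring B absorbs in that region. The lactone is not formed, so hydrogenolysis of two benzyl groups, a seven-membered lactonisation and the formylation follow.
- Comparison: A6 is as fragile as 14 and is made by the same chemistry. The key step forms one ring where the chosen step forms two. Three steps follow its key step against two, so the total is one step longer, in exchange for a lactonisation that is classical for depsidones.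

Key step: step 10

Remark on the chemistry: the target has no stereocentre; the only stereochemical element in the route is the (E) geometry of the dichlorovinyl ether in 10 and 11, which is lost in step 8. Compounds 1 and 18 are taken as purchasable.

## Route

Step 1
Reactants: 1 2-hydroxy-6-methylacetophenone
Product: 3 2,5-dihydroxy-6-methylacetophenone [1-(3,6-dihydroxy-2-methylphenyl)ethan-1-one], via potassium aryl sulfate 2 (not isolated)
Conditions: K2S2O8, NaOH, H2O, 0 → 20 °C; recover unreacted 1; then HCl, 90 °C
Reagents that add atoms: potassium peroxodisulfate, [K+].[K+].[O-]S(=O)(=O)OOS(=O)(=O)[O-]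
Why: Elbs persulfate oxidation: the phenoxide of 1 attacks a peroxide oxygen through its only free para carbon to give the aryl sulfate 2, whose S–O bond is cleaved by hot acid; conversion is expected to be partial and 1 is recovered before the hydrolysis.

Step 2
Reactants: 3 2,5-dihydroxy-6-methylacetophenone; 4 acetone
Product: 5 6-hydroxy-2,2,5-trimethylchroman-4-one
Conditions: 4 (5 equiv), pyrrolidine (0.5 equiv), MeOH, 50 °C, Ar
Reagents that add atoms: none
Why: Kabbe condensation: amine-catalysed aldol condensation of the acetyl group with acetone followed by oxa-Michael closure by the ortho hydroxyl; the other hydroxyl is meta to the acyl group and cannot cyclise, and argon protects the hydroquinone from air oxidation.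

Step 3
Reactants: 5 6-hydroxy-2,2,5-trimethylchroman-4-one
Product: 6 6-hydroxy-2,2,5-trimethyl-4-oxochromane-7-carbaldehyde
Conditions: MgCl2, Et3N, (CH2O)n, MeCN, reflux; 1 M HCl
Reagents that add atoms: paraformaldehyde (as formaldehyde), C=O
Why: Casnati–Skattebøl ortho-formylation: the magnesium phenoxide binds formaldehyde and delivers it to the ortho carbon, and a second formaldehyde oxidises the benzylic alkoxide by hydride transfer; C5 is blocked by methyl, so only C7 can react.

Step 4
Reactants: 6 6-hydroxy-2,2,5-trimethyl-4-oxochromane-7-carbaldehyde
Product: 7 6,7-dihydroxy-2,2,5-trimethylchroman-4-one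
Conditions: 30% H2O2, NaOH, THF/H2O, 0 °C → rt, Ar; HCl
Reagents that add atoms: hydrogen peroxide, OO
Why: Dakin oxidation: hydroperoxide adds to the aldehyde, the aryl group with its ortho phenoxide migrates to oxygen and the formate is hydrolysed in the same medium; the aryl ketone at C4 does not undergo Baeyer–Villiger reaction under these conditions.

Step 5
Reactants: 7 6,7-dihydroxy-2,2,5-trimethylchroman-4-one
Product: 8 7-(allyloxy)-6-hydroxy-2,2,5-trimethylchroman-4-one
Conditions: CH2=CHCH2Br (1.05 equiv), K2CO3 (1.0 equiv), DMF, 0 °C → rt
Reagents that add atoms: allyl bromide, C=CCBr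
Why: Williamson etherification: the 7-hydroxyl is para to the ketone (a vinylogous acid) and unhindered, so it alone is ionised and alkylated by one equivalent of carbonate; the allyl ether cannot migrate to O6 in the next step, as a silyl or acyl group would.

Step 6
Reactants: 8 7-(allyloxy)-6-hydroxy-2,2,5-trimethylchroman-4-one; 9 trichloroethylene
Product: 10 7-(allyloxy)-6-[(E)-1,2-dichlorovinyloxy]-2,2,5-trimethylchroman-4-one
Conditions: 9 (2 equiv), K2CO3 (2 equiv), DMF, 70 °C, Ar
Reagents that add atoms: none
Why: Base-mediated dichlorovinylation of a phenol: carbonate turns 9 into dichloroacetylene at low stationary concentration (made and consumed in solution, never isolated) and the 6-phenoxide adds to it in anti fashion, which gives the (E) ether; the small linear electrophile suits the hindered oxygen between methyl and allyloxy.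

Step 7
Reactants: 10 7-(allyloxy)-6-[(E)-1,2-dichlorovinyloxy]-2,2,5-trimethylchroman-4-one
Product: 11 6-[(E)-1,2-dichlorovinyloxy]-7-hydroxy-2,2,5-trimethylchroman-4-one
Conditions: Pd(PPh3)4 (5 mol%), morpholine (5 equiv), THF, rt
Reagents that add atoms: none
Why: Tsuji–Trost deallylation: zerovalent palladium ionises the allyl aryl ether and morpholine captures the allyl complex; the vinylic C–Cl bonds do not add to Pd(PPh3)4 at room temperature, and the step is placed here so that palladium never meets the ynol ether.

Step 8
Reactants: 11 6-[(E)-1,2-dichlorovinyloxy]-7-hydroxy-2,2,5-trimethylchroman-4-one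
Product: 14 6-(ethynyloxy)-7-hydroxy-2,2,5-trimethylchroman-4-one, via dilithium chloroalkyne 12 (not isolated), via trilithium acetylide 13 (not isolated)
Conditions: LiN(i-Pr)2 (3.5 equiv), THF, −78 °C; n-BuLi (1.3 equiv), −78 °C; sat. NH4Cl, −78 → 0 °C; used at once
Reagents that add atoms: none
Why: Dichlorovinyl ether to alkynyl ether: the amide base forms the 7-phenoxide and the C3 enolate (which mask the phenol and the ketone against n-BuLi) and eliminates HCl to the chloroalkyne 12, n-BuLi then exchanges chlorine for lithium to give 13, and the cold quench protonates all three anionic sites.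

Step 9
Reactants: 14 6-(ethynyloxy)-7-hydroxy-2,2,5-trimethylchroman-4-one; 15 but-2-ynoic acid
Product: 17 6-(ethynyloxy)-2,2,5-trimethyl-4-oxochroman-7-yl but-2-ynoate, via but-2-ynoic anhydride 16 (not isolated)
Conditions: 15 (2.4 equiv), DCC (1.2 equiv), CH2Cl2, 0 °C, filter; then 14, i-Pr2NEt (1.5 equiv), DMAP (5 mol%), −20 → 0 °C
Reagents that add atoms: none
Why: Steglich-type acylation with the preformed symmetrical anhydride 16: the acid is activated before it meets 14 because free carboxylic acids add across ynol ethers, the amine holds the liberated acid as carboxylate, and the acidic phenol para to the ketone acylates quickly at low temperature.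

Step 10
Reactants: 17 6-(ethynyloxy)-2,2,5-trimethyl-4-oxochroman-7-yl but-2-ynoate; 18 2-ethynyl-4,4,5,5-tetramethyl-1,3,2-dioxaborolane
Product: 19 depsidone boronate: 2,2,5-trimethylchroman-4-one whose O6 is bonded to C2′ and whose O7 is bonded through C(=O) to C1′ of ring A, which carries CH3 at C6′ and a 4,4,5,5-tetramethyl-1,3,2-dioxaborolan-2-yl group at C4′ (C3′ and C5′ are CH)
Conditions: Cp*RuCl(cod) (10 mol%), 18 (3 equiv), ClCH2CH2Cl, 40 °C, slow addition of 17, Ar
Reagents that add atoms: none
Why: The divalent ruthenium fragment Cp*RuCl binds both alkynes of 17 and couples them oxidatively, joining the carbonyl-bearing carbon of the ynoate to the oxygen-bearing carbon of the ynol ether; this C1′–C2′ bond closes the seven-membered lactone as part of a bicyclic ruthenacyclopentadiene whose metal-bound carbons carry CH3 and H. Alkyne 18 then inserts and reductive elimination forms the last C–C bond, so ring A is closed by a metal-templated (2+2+2) union of three two-carbon units. The closest known reaction type is the Cp*RuCl(cod)-catalysed cyclotrimerisation of tethered diynes, ester-tethered ones included, with terminal alkynes and alkynylboronates; aryl ethynyl ethers are known partners in related rhodium-catalysed reactions, and a tether that closes a seven-membered ring is at the long end of what has been used. The electron-poor ynoate and the electron-rich ynol ether are a matched pair for oxidative coupling, and the ortho-phenylene spacer holds them close, which should offset the cost of the s-cis ester geometry that the lactone demands. The step needs one orientation of 18: its boron-bearing carbon must bond to the CH terminus of the ruthenacycle and its CH carbon to the methyl-bearing terminus, the usual meta outcome for unsymmetrical diynes, secured by the bulk of the pinacolboryl group, which avoids the methyl group and the Cp* ligand; this puts boron para to the lactone carbonyl carbon, where the hydroxyl is needed. Slow addition of 17 to catalyst and excess 18 is meant to suppress oligomerisation of 17, and the chelating diyne should outcompete trimerisation of 18. No stereocentre is formed.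

Step 11
Reactants: 19 depsidone boronate
Product: 20 desformyl mollicellin A (ring A with OH at C4′, CH at C3′ and C5′, CH3 at C6′)
Conditions: KHSO5 (as 2KHSO5·KHSO4·K2SO4), acetone/H2O, 0 °C → rt, 15 min; aq NaHSO3
Reagents that add atoms: potassium peroxymonosulfate, [K+].[O-]S(=O)(=O)OO
Why: Oxidation of an aryl boronate: the peroxide oxygen adds to boron, the aryl group migrates from boron to oxygen at the same carbon and the borate is hydrolysed; the medium is neutral to slightly acidic, which spares the base-labile lactone, and the short reaction time limits over-oxidation of the phenol.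

Step 12
Reactants: 20 desformyl mollicellin A
Product: 21 mollicellin A
Conditions: Cl2CHOMe (2 equiv), TiCl4 (4 equiv), CH2Cl2, −20 → 0 °C; 1 M HCl
Reagents that add atoms: dichloromethyl methyl ether, COC(Cl)Cl
Why: Rieche formylation: TiCl4 forms the titanium phenoxide, ionises the chloro ether and delivers the electrophile to C3′, the ortho carbon flanked by the phenoxide and the diaryl ether oxygen (chelation and activation by both oxygens), and aqueous work-up gives the aldehyde, which is then held by a hydrogen bond to the phenol; C5′ is flanked by the methyl group and ring B is deactivated by its ketone and ester oxygen.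

## Compound list

1 | 2-hydroxy-6-methylacetophenone | CC(=O)c1c(C)cccc1O | starting material
2 | potassium 3-acetyl-4-hydroxy-2-methylphenyl sulfate | CC(=O)c1c(C)c(OS(=O)(=O)[O-])ccc1O.[K+] | intermediate
3 | 2,5-dihydroxy-6-methylacetophenone | CC(=O)c1c(C)c(O)ccc1O | intermediate
4 | acetone | CC(C)=O | starting material
5 | 6-hydroxy-2,2,5-trimethylchroman-4-one | CC1(C)CC(=O)c2c(C)c(O)ccc2O1 | intermediate
6 | 6-hydroxy-2,2,5-trimethyl-4-oxochromane-7-carbaldehyde | CC1(C)CC(=O)c2c(C)c(O)c(C=O)cc2O1 | intermediate
7 | 6,7-dihydroxy-2,2,5-trimethylchroman-4-one | CC1(C)CC(=O)c2c(C)c(O)c(O)cc2O1 | intermediate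
8 | 7-(allyloxy)-6-hydroxy-2,2,5-trimethylchroman-4-one | CC1(C)CC(=O)c2c(C)c(O)c(OCC=C)cc2O1 | intermediate
9 | trichloroethylene | ClC=C(Cl)Cl | starting material
10 | 7-(allyloxy)-6-[(E)-1,2-dichlorovinyloxy]-2,2,5-trimethylchroman-4-one | CC1(C)CC(=O)c2c(C)c(O/C(Cl)=C\Cl)c(OCC=C)cc2O1 | intermediate
11 | 6-[(E)-1,2-dichlorovinyloxy]-7-hydroxy-2,2,5-trimethylchroman-4-one | CC1(C)CC(=O)c2c(C)c(O/C(Cl)=C\Cl)c(O)cc2O1 | intermediate
12 | dilithium salt (7-phenoxide, C3–C4 enolate) of 6-(chloroethynyloxy)-7-hydroxy-2,2,5-trimethylchroman-4-one | ClC#COc1c(C)c2c(cc1[O-])OC(C)(C)C=C2[O-].[Li+].[Li+] | intermediate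
13 | trilithium salt (7-phenoxide, C3–C4 enolate, acetylide) of 6-(ethynyloxy)-7-hydroxy-2,2,5-trimethylchroman-4-one | [Li]C#COc1c(C)c2c(cc1[O-])OC(C)(C)C=C2[O-].[Li+].[Li+] | intermediate
14 | 6-(ethynyloxy)-7-hydroxy-2,2,5-trimethylchroman-4-one | CC1(C)CC(=O)c2c(C)c(OC#C)c(O)cc2O1 | intermediate
15 | but-2-ynoic acid | CC#CC(=O)O | starting material
16 | but-2-ynoic anhydride | CC#CC(=O)OC(=O)C#CC | intermediate
17 | 6-(ethynyloxy)-2,2,5-trimethyl-4-oxochroman-7-yl but-2-ynoate | CC#CC(=O)Oc1cc2c(c(C)c1OC#C)C(=O)CC(C)(C)O2 | intermediate
18 | 2-ethynyl-4,4,5,5-tetramethyl-1,3,2-dioxaborolane | C#CB1OC(C)(C)C(C)(C)O1 | starting material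
19 | depsidone boronate (desformyl mollicellin A with pinacolboryl in place of OH at C4′) | CC1(C)OB(OC1(C)C)c1cc(C)c2c(c1)Oc1c(C)c3c(cc1OC2=O)OC(C)(C)CC3=O | intermediate
20 | desformyl mollicellin A | Cc1cc(O)cc2c1C(=O)Oc1cc3c(c(C)c1O2)C(=O)CC(C)(C)O3 | intermediate
21 | mollicellin A | Cc1cc(O)c(C=O)c2c1C(=O)Oc1cc3c(c(C)c1O2)C(=O)CC(C)(C)O3 | target

## Step count and least certain steps

Total: 12 steps. Longest linear sequence: 12 steps, from 1 to 21; compounds 4, 9, 15 and 18 are purchased.

**Step 10 (key step).** The ruthenacycle that contains the seven-membered ring may form too slowly, because the tether is long and the ester must adopt its s-cis geometry. Trimerisation of 18, oligomerisation of 17 or vinylidene chemistry at the terminal ynol ether could then take over, and 18 could also insert in the reverse orientation.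
- Fallback, from 8 back to 19, building the ether and lactone classically and adding boron last:
- Phenol 8 and commercial 2-fluoro-6-methylbenzaldehyde would undergo nucleophilic aromatic substitution (Cs2CO3, DMSO, 90 °C) to give 2-{[7-(allyloxy)-2,2,5-trimethyl-4-oxochroman-6-yl]oxy}-6-methylbenzaldehyde F1.
- Pinnick oxidation (NaClO2, NaH2PO4, 2-methylbut-2-ene) would give 2-{[7-(allyloxy)-2,2,5-trimethyl-4-oxochroman-6-yl]oxy}-6-methylbenzoic acid F2.
- Deallylation with Pd(PPh3)4 and morpholine would give 2-[(7-hydroxy-2,2,5-trimethyl-4-oxochroman-6-yl)oxy]-6-methylbenzoic acid F3.
- Carbodiimide lactonisation at high dilution (EDC·HCl, DMAP) would give the boron-free depsidone F4.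
- Iridium-catalysed C–H borylation ([Ir(OMe)(cod)]2, 4,4′-di-tert-butyl-2,2′-bipyridine, B2pin2) is sterically directed to C4′, the only ring A C–H without an ortho substituent, and would give 19.

**Step 8.** Enolisation may be incomplete, so that butyl adds to the ketone; the enolate may open by retro-oxa-Michael reaction if the mixture warms; or the 7-phenoxide may attack the chloroalkyne.
- Fallback, from 11 back to 14, with covalent masking:
- TBSOTf and Et3N would convert 11 into 4,7-bis(tert-butyldimethylsilyloxy)-6-[(E)-1,2-dichlorovinyloxy]-2,2,5-trimethyl-2H-chromene F5, a silyl enol ether and aryl silyl ether. Silyl migration is no longer possible, because O6 is already etherified.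
- n-BuLi (2.3 equiv, THF, −78 °C) would give 4,7-bis(tert-butyldimethylsilyloxy)-6-(ethynyloxy)-2,2,5-trimethyl-2H-chromene F6.
- n-Bu4NF at −20 °C followed by pH 7 buffer would release 14.

**Step 9.** Carboxylate or the phenol may add across the ynol ether, DMAP or the amine may add in conjugate fashion to the ynoate, or the ynoate may isomerise to the allenoate.
- Fallback, from 14 back to 17, with neither acid nor amine:
- N,O-bis(trimethylsilyl)acetamide would convert 14 into 6-(ethynyloxy)-2,2,5-trimethyl-7-(trimethylsilyloxy)chroman-4-one F7.
- But-2-ynoyl fluoride F8 would be made separately from 15 (cyanuric fluoride, pyridine).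
- Fluoride-catalysed acyl transfer between F7 and F8 (catalytic n-Bu4NF, MeCN, 0 °C) would give 17 with loss of the silyl group as its fluoride.

**Step 12.** Formylation may occur at C5′, between the hydroxyl and the methyl group, or twice, and the strong Lewis acid may open the lactone or the pyranone.
- Fallback, from 20 to 21, using the same electrophile preference to block C5′:
- NBS (1 equiv, MeCN, −20 °C) would give 5′-bromo desformyl mollicellin A F9.
- Rieche formylation, now possible only at C3′, would give 5′-bromo mollicellin A F10.
- Transfer hydrogenolysis (Pd(OAc)2, PPh3, HCO2H, Et3N, DMF, 60 °C) would remove bromine and give 21.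

**Step 3.** Formaldehyde may hydroxymethylate the position alpha to the ketone under the soft-enolising magnesium conditions, and attack at C7, para to the acyl group, may be slow.
- Fallback, from 5 back to 7, with direct oxygen transfer and no carbon detour:
- The pentavalent iodine reagent IBX (DMF, rt) would oxidise the phenol at its only free ortho position to 2,2,5-trimethylchromane-4,6,7-trione F11.
- Aqueous Na2S2O4 would reduce it to 7.

## Further compounds

F1 | step 10 | 2-{[7-(allyloxy)-2,2,5-trimethyl-4-oxochroman-6-yl]oxy}-6-methylbenzaldehyde | O=Cc1c(C)cccc1Oc1c(C)c2c(cc1OCC=C)OC(C)(C)CC2=O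
F2 | step 10 | 2-{[7-(allyloxy)-2,2,5-trimethyl-4-oxochroman-6-yl]oxy}-6-methylbenzoic acid | OC(=O)c1c(C)cccc1Oc1c(C)c2c(cc1OCC=C)OC(C)(C)CC2=O
F3 | step 10 | 2-[(7-hydroxy-2,2,5-trimethyl-4-oxochroman-6-yl)oxy]-6-methylbenzoic acid | OC(=O)c1c(C)cccc1Oc1c(C)c2c(cc1O)OC(C)(C)CC2=O
F4 | step 10 | boron-free depsidone (19 with H in place of the boryl group at C4′) | Cc1cccc2c1C(=O)Oc1cc3c(c(C)c1O2)C(=O)CC(C)(C)O3
F5 | step 8 | 4,7-bis(tert-butyldimethylsilyloxy)-6-[(E)-1,2-dichlorovinyloxy]-2,2,5-trimethyl-2H-chromene | CC1(C)C=C(O[Si](C)(C)C(C)(C)C)c2c(C)c(O/C(Cl)=C\Cl)c(O[Si](C)(C)C(C)(C)C)cc2O1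
F6 | step 8 | 4,7-bis(tert-butyldimethylsilyloxy)-6-(ethynyloxy)-2,2,5-trimethyl-2H-chromene | CC1(C)C=C(O[Si](C)(C)C(C)(C)C)c2c(C)c(OC#C)c(O[Si](C)(C)C(C)(C)C)cc2O1
F7 | step 9 | 6-(ethynyloxy)-2,2,5-trimethyl-7-(trimethylsilyloxy)chroman-4-one | CC1(C)CC(=O)c2c(C)c(OC#C)c(O[Si](C)(C)C)cc2O1
F8 | step 9 | but-2-ynoyl fluoride | CC#CC(F)=O
F9 | step 12 | 5′-bromo desformyl mollicellin A (Br on the ring A carbon between OH and CH3) | Cc1c(Br)c(O)cc2c1C(=O)Oc1cc3c(c(C)c1O2)C(=O)CC(C)(C)O3
F10 | step 12 | 5′-bromo mollicellin A | Cc1c(Br)c(O)c(C=O)c2c1C(=O)Oc1cc3c(c(C)c1O2)C(=O)CC(C)(C)O3
F11 | step 3 | 2,2,5-trimethylchromane-4,6,7-trione | CC1(C)CC(=O)C2=C(C)C(=O)C(=O)C=C2O1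
A1 | alternative 1 | pentacarbonyl{[(E)-2-(benzyloxy)ethenyl][2-methyl-1-(2-(prop-1-yn-1-yl)-1,3-dioxolan-2-yl)propan-2-yloxy]methylidene}chromium | CC#CC1(OCCO1)CC(C)(C)OC(/C=C/OCc1ccccc1)=[Cr](=C=O)(=C=O)(=C=O)(=C=O)=C=O
A2 | alternative 1 | 7-(benzyloxy)-6-hydroxy-2,2,5-trimethylchroman-4-one ethylene ketal | CC1(C)CC2(OCCO2)c2c(C)c(O)c(OCc3ccccc3)cc2O1
A3 | alternative 2 | 7-iodo-3,8-dimethoxy-1-methyl-11-oxo-11H-dibenzo[b,e][1,4]dioxepine-4-carbaldehyde | COc1cc(C)c2c(c1C=O)Oc1cc(I)c(OC)cc1OC2=O
A4 | alternative 2 | 7-(3-hydroxy-3-methylbut-1-yn-1-yl)-3,8-dimethoxy-1,6-dimethyl-11-oxo-11H-dibenzo[b,e][1,4]dioxepine-4-carbaldehyde | COc1cc(C)c2c(c1C=O)Oc1c(C)c(C#CC(C)(C)O)c(OC)cc1OC2=O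
A5 | alternative 3 | benzyl 2-diazo-4-methyl-3-oxopent-4-enoate | C=C(C)C(=O)C(=[N+]=[N-])C(=O)OCc1ccccc1
A6 | alternative 3 | 7-(benzyloxy)-6-(ethynyloxy)-2,2,5-trimethylchroman-4-one | CC1(C)CC(=O)c2c(C)c(OC#C)c(OCc3ccccc3)cc2O1
A7 | alternative 3 | benzyl 2-[(7-benzyloxy-2,2,5-trimethyl-4-oxochroman-6-yl)oxy]-4-hydroxy-6-methylbenzoate | O=C(OCc1ccccc1)c1c(C)cc(O)cc1Oc1c(C)c2c(cc1OCc1ccccc1)OC(C)(C)CC2=O
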